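Ring A'' of the apigenin half carries oxygen on C5'', C7'', C8'' and C8a''. The 8- versus 6-aryloxy question arises only if ring C'' is closed after ring A''. The order is therefore reversed. The C7''–C8'' bond is cut, so ring A'' is grown on a finished 4-pyranone (ring C'') in which O1''–C8a'' and the C8''–O–aryl ether already exist. One base-induced vinylogous Dieckmann closure forms that bond, closes the ring and, by enolisation, delivers the 5'',7''-diol. The precursor is a 6-aryl-4-pyranone with the flavonyl-phenoxymethyl group on C2 and a methyl 3-oxopropanoate chain on C3.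

Key step: step 8

Remarks on the chemistry
* Locants: unprimed = genkwanin half, double-primed = rings A''/C'' of the apigenin half, triple-primed = its ring B. The target has no stereocentre. The two transient compounds with an sp3 CH between carbonyl groups are drawn as keto tautomers without configuration.
* Assumption: 1-(benzyloxy)-4-ethynylbenzene and the potassium salts of mono-tert-butyl and monomethyl malonate are taken as catalogue chemicals.
* C8'' and its ether oxygen enter as an aryloxyacetic acid. No radical halogenation therefore has to be run beside benzyl ethers.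
* The pyranone is made from a β-keto ester with a single ketone, so its closure has no regiochemical option.
* The C3 ester is then homologated with a magnesium malonate. No strong-base carboxylation is needed next to the acidic C8'' methylene.
* O5 is benzylated only after O4' is alkylated, which follows the natural reactivity order of genkwanin.
* Mass balance of the key step: C46H36O11 → C45H32O10 + CH3OH.

Step 1
Reactants: 1 genkwanin; 2 methyl bromoacetate
Product: 4 methyl 2-[4-(5-benzyloxy-7-methoxy-4-oxo-4H-chromen-2-yl)phenoxy]acetate, via 5-hydroxy aryloxyacetate 3 (not isolated)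
Conditions: 2 (1.05 equiv), K2CO3 (1.2 equiv), DMF, rt; then BnBr (2 equiv), K2CO3 (3 equiv), cat. Bu4NI, 70 °C
Reagents that add atoms: benzyl bromide, BrCc1ccccc1
Why: Two Williamson etherifications in one flask: the free 4'-OH is much more acidic and nucleophilic than the 5-OH hydrogen-bonded to C4=O, so one equivalent of 2 should go to O4' at room temperature, and only then do excess benzyl bromide and heat force the chelated 5-OH to react.

Step 2
Reactants: 4 methyl 2-[4-(5-benzyloxy-7-methoxy-4-oxo-4H-chromen-2-yl)phenoxy]acetate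
Product: 5 2-[4-(5-benzyloxy-7-methoxy-4-oxo-4H-chromen-2-yl)phenoxy]acetic acid
Conditions: LiOH·H2O (1.5 equiv), THF–H2O 3:1, 0 °C → rt; 1 M HCl to pH 3
Reagents that add atoms: lithium hydroxide, [Li+].[OH-]
Why: Ester saponification; an aryloxyacetate is activated enough to be cleaved by dilute LiOH at or below room temperature, conditions under which the flavone pyranone ring and both ethers persist.

Step 3
Reactants: 5 2-[4-(5-benzyloxy-7-methoxy-4-oxo-4H-chromen-2-yl)phenoxy]acetic acid; 6 potassium mono-tert-butyl malonate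
Product: 8 tert-butyl 4-[4-(5-benzyloxy-7-methoxy-4-oxo-4H-chromen-2-yl)phenoxy]-3-oxobutanoate, via aryloxyacetyl imidazolide 7 (not isolated)
Conditions: CDI (1.1 equiv), THF, rt; then 6 (2 equiv), MgCl2 (2 equiv), Et3N (3 equiv), MeCN (premixed), rt → 40 °C; cold 1 M HCl
Reagents that add atoms: 1,1'-carbonyldiimidazole, O=C(n1ccnc1)n1ccnc1 (imidazolyl group of transient 7 only)
Why: Masamune–Brooks β-keto ester synthesis (acyl imidazolide plus magnesium malonate half-ester enolate, then decarboxylation), which runs close to neutrality and so leaves the flavone untouched.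

Step 4
Reactants: 9 1-(benzyloxy)-4-ethynylbenzene
Product: 11 3-[4-(benzyloxy)phenyl]prop-2-ynoic acid, via lithium acetylide 10 (not isolated)
Conditions: n-BuLi (1.05 equiv), THF, −78 °C; CO2 (dried gas), −78 °C → rt; 1 M HCl
Reagents that add atoms: carbon dioxide, O=C=O; n-butyllithium, [Li]CCCC (lithium of transient 10 only)
Why: Deprotonation of a terminal alkyne and carboxylation of the lithium acetylide, a standard route to arylpropiolic acids to which the benzyl ether is inert.

Step 5
Reactants: 11 3-[4-(benzyloxy)phenyl]prop-2-ynoic acid; 8 tert-butyl 4-[4-(5-benzyloxy-7-methoxy-4-oxo-4H-chromen-2-yl)phenoxy]-3-oxobutanoate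
Product: 14 tert-butyl 6-[4-(benzyloxy)phenyl]-2-{[4-(5-benzyloxy-7-methoxy-4-oxo-4H-chromen-2-yl)phenoxy]methyl}-4-oxo-4H-pyran-3-carboxylate, via alkynoyl chloride 12 (not isolated), via acyclic tricarbonyl ester 13 (not isolated)
Conditions: 11, (COCl)2 (1.2 equiv), cat. DMF, CH2Cl2, 0 °C → rt, evaporate; then 8, MgCl2 (2 equiv), pyridine (3 equiv), CH2Cl2, 0 °C → rt, then 35 °C
Reagents that add atoms: oxalyl chloride, O=C(Cl)C(=O)Cl (chlorine of transient 12 only)
Why: C-acylation of a magnesium β-keto ester enolate with an alkynoyl chloride followed by 6-endo-dig oxa-Michael closure is the classical entry to 4-pyranone-3-carboxylates, and since 8 holds a single ketone only that oxygen can become O1'', which places the aryloxymethyl group on C2 without regiochemical choice.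

Step 6
Reactants: 14 tert-butyl 6-[4-(benzyloxy)phenyl]-2-{[4-(5-benzyloxy-7-methoxy-4-oxo-4H-chromen-2-yl)phenoxy]methyl}-4-oxo-4H-pyran-3-carboxylate
Product: 15 6-[4-(benzyloxy)phenyl]-2-{[4-(5-benzyloxy-7-methoxy-4-oxo-4H-chromen-2-yl)phenoxy]methyl}-4-oxo-4H-pyran-3-carboxylic acid
Conditions: TFA–CH2Cl2 1:4, 0 °C → rt
Reagents that add atoms: none
Why: Acidolysis of a tert-butyl ester (alkyl–oxygen cleavage via the tert-butyl cation) avoids hydroxide, which would attack the pyranone, while short exposure to dilute TFA should spare the aryl benzyl ethers, and a 4-pyranone-3-carboxylic acid does not decarboxylate at room temperature.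

Step 7
Reactants: 15 6-[4-(benzyloxy)phenyl]-2-{[4-(5-benzyloxy-7-methoxy-4-oxo-4H-chromen-2-yl)phenoxy]methyl}-4-oxo-4H-pyran-3-carboxylic acid; 16 potassium monomethyl malonate
Product: 18 methyl 3-(6-[4-(benzyloxy)phenyl]-2-{[4-(5-benzyloxy-7-methoxy-4-oxo-4H-chromen-2-yl)phenoxy]methyl}-4-oxo-4H-pyran-3-yl)-3-oxopropanoate, via pyranone-3-carbonyl imidazolide 17 (not isolated)
Conditions: CDI (1.1 equiv), THF, rt → 40 °C; then 16 (2 equiv), MgCl2 (2 equiv), Et3N (3 equiv), MeCN (premixed), rt → 40 °C; cold 0.5 M HCl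
Reagents that add atoms: 1,1'-carbonyldiimidazole, O=C(n1ccnc1)n1ccnc1 (imidazolyl group of transient 17 only)
Why: Second Masamune–Brooks homologation; the weakly basic magnesium enolate acylates at carbon and decarboxylates to the methyl β-keto ester without the strong base that would otherwise engage the acidic C8'' methylene.

Step 8
Reactants: 18 methyl 3-(6-[4-(benzyloxy)phenyl]-2-{[4-(5-benzyloxy-7-methoxy-4-oxo-4H-chromen-2-yl)phenoxy]methyl}-4-oxo-4H-pyran-3-yl)-3-oxopropanoate
Product: 20 2-[4-(benzyloxy)phenyl]-8-[4-(5-benzyloxy-7-methoxy-4-oxo-4H-chromen-2-yl)phenoxy]-5,7-dihydroxy-4H-chromen-4-one (5,4'''-di-O-benzyl target), via ring-closed trione tautomer 19 (not isolated)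
Conditions: LiHMDS (3.5 equiv), THF (0.01 M), −78 °C → rt, then 40 °C; AcOH quench
Reagents that add atoms: none
Why: Proposed new method: LiHMDS first removes the most acidic proton (C6''H2 of the β-keto ester) and a further equivalent takes a C8'' proton, which is acidified vinylogously through C8a''=C4a'' by the C4'' and C5'' carbonyls and inductively by the aryloxy oxygen; the C8'' terminus of this extended enolate adds to ester carbon C7'', methoxide leaves and then deprotonates 19, whose double enolisation to the resorcinol dianion makes the sequence irreversible. The closest known reaction types are the Claisen-mode aromatisations of poly-β-keto ester polyanions and the lateral deprotonation–condensation of 2-methyl-4-pyranones, but their union in an intramolecular acylation that turns a pyranone into a chromone has not been shown. Ring A'' closes in the 6-exo-trig (Dieckmann) mode and C7''–C8'' is the only new skeletal bond. No stereocentre results, because the sp3 C8'' of 19 is planarised on aromatisation. The step needs C-acylation at C8'' rather than O-acylation by O4'', intermolecular condensation or nucleophilic opening of a pyranone: C8'' is the only carbanion that reaches C7'' through a six-membered carbocyclic transition state, lithium bridging O4'' and O5'' should hold the chain in the rotamer that points C7'' at C8'', an O-acylated enol lactone would be reopened by methoxide, and a non-nucleophilic amide base at high dilution addresses the rest. Since O1''–C8a'' and C8''–OAr are never broken, the 6-aryloxy isomer cannot arise.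

Step 9
Reactants: 20 2-[4-(benzyloxy)phenyl]-8-[4-(5-benzyloxy-7-methoxy-4-oxo-4H-chromen-2-yl)phenoxy]-5,7-dihydroxy-4H-chromen-4-one
Product: 21 5,7-dihydroxy-8-[4-(5-hydroxy-7-methoxy-4-oxo-4H-chromen-2-yl)phenoxy]-2-(4-hydroxyphenyl)-4H-chromen-4-one (target, CNP0424791.0)
Conditions: H2 (1 atm), 10% Pd/C, THF–MeOH 1:1, rt
Reagents that add atoms: none
Why: Catalytic hydrogenolysis of aryl benzyl ethers under neutral conditions, which leaves the diaryl ether, the 7-methyl ether and both C2=C3 bonds alone and offers no acid that could trigger a Wessely–Moser isomerisation.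

Compound list
1 | genkwanin | COc1cc(O)c2c(=O)cc(-c3ccc(O)cc3)oc2c1 | starting material
2 | methyl bromoacetate | COC(=O)CBr | starting material
3 | methyl 2-[4-(5-hydroxy-7-methoxy-4-oxo-4H-chromen-2-yl)phenoxy]acetate | COC(=O)COc1ccc(-c2cc(=O)c3c(O)cc(OC)cc3o2)cc1 | intermediate
4 | methyl 2-[4-(5-benzyloxy-7-methoxy-4-oxo-4H-chromen-2-yl)phenoxy]acetate | COC(=O)COc1ccc(-c2cc(=O)c3c(OCc4ccccc4)cc(OC)cc3o2)cc1 | intermediate
5 | 2-[4-(5-benzyloxy-7-methoxy-4-oxo-4H-chromen-2-yl)phenoxy]acetic acid | OC(=O)COc1ccc(-c2cc(=O)c3c(OCc4ccccc4)cc(OC)cc3o2)cc1 | intermediate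
6 | potassium mono-tert-butyl malonate | CC(C)(C)OC(=O)CC(=O)[O-].[K+] | starting material
7 | 1-{2-[4-(5-benzyloxy-7-methoxy-4-oxo-4H-chromen-2-yl)phenoxy]acetyl}imidazole | O=C(COc1ccc(-c2cc(=O)c3c(OCc4ccccc4)cc(OC)cc3o2)cc1)n1ccnc1 | intermediate
8 | tert-butyl 4-[4-(5-benzyloxy-7-methoxy-4-oxo-4H-chromen-2-yl)phenoxy]-3-oxobutanoate | CC(C)(C)OC(=O)CC(=O)COc1ccc(-c2cc(=O)c3c(OCc4ccccc4)cc(OC)cc3o2)cc1 | intermediate
9 | 1-(benzyloxy)-4-ethynylbenzene | C#Cc1ccc(OCc2ccccc2)cc1 | starting material
10 | lithium [4-(benzyloxy)phenyl]acetylide | [Li]C#Cc1ccc(OCc2ccccc2)cc1 | intermediate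
11 | 3-[4-(benzyloxy)phenyl]prop-2-ynoic acid | OC(=O)C#Cc1ccc(OCc2ccccc2)cc1 | intermediate
12 | 3-[4-(benzyloxy)phenyl]prop-2-ynoyl chloride | ClC(=O)C#Cc1ccc(OCc2ccccc2)cc1 | intermediate
13 | tert-butyl 2-{2-[4-(5-benzyloxy-7-methoxy-4-oxo-4H-chromen-2-yl)phenoxy]acetyl}-5-[4-(benzyloxy)phenyl]-3-oxopent-4-ynoate (keto form drawn; present as enol or magnesium chelate) | CC(C)(C)OC(=O)C(C(=O)COc1ccc(-c2cc(=O)c3c(OCc4ccccc4)cc(OC)cc3o2)cc1)C(=O)C#Cc1ccc(OCc2ccccc2)cc1 | intermediate
14 | tert-butyl 6-[4-(benzyloxy)phenyl]-2-{[4-(5-benzyloxy-7-methoxy-4-oxo-4H-chromen-2-yl)phenoxy]methyl}-4-oxo-4H-pyran-3-carboxylate | CC(C)(C)OC(=O)c1c(COc2ccc(-c3cc(=O)c4c(OCc5ccccc5)cc(OC)cc4o3)cc2)oc(-c2ccc(OCc3ccccc3)cc2)cc1=O | intermediate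
15 | 6-[4-(benzyloxy)phenyl]-2-{[4-(5-benzyloxy-7-methoxy-4-oxo-4H-chromen-2-yl)phenoxy]methyl}-4-oxo-4H-pyran-3-carboxylic acid | OC(=O)c1c(COc2ccc(-c3cc(=O)c4c(OCc5ccccc5)cc(OC)cc4o3)cc2)oc(-c2ccc(OCc3ccccc3)cc2)cc1=O | intermediate
16 | potassium monomethyl malonate | COC(=O)CC(=O)[O-].[K+] | starting material
17 | imidazolide of acid 15 | O=C(c1c(COc2ccc(-c3cc(=O)c4c(OCc5ccccc5)cc(OC)cc4o3)cc2)oc(-c2ccc(OCc3ccccc3)cc2)cc1=O)n1ccnc1 | intermediate
18 | methyl 3-(6-[4-(benzyloxy)phenyl]-2-{[4-(5-benzyloxy-7-methoxy-4-oxo-4H-chromen-2-yl)phenoxy]methyl}-4-oxo-4H-pyran-3-yl)-3-oxopropanoate (key-step precursor) | COC(=O)CC(=O)c1c(COc2ccc(-c3cc(=O)c4c(OCc5ccccc5)cc(OC)cc4o3)cc2)oc(-c2ccc(OCc3ccccc3)cc2)cc1=O | intermediate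
19 | 2-[4-(benzyloxy)phenyl]-8-[4-(5-benzyloxy-7-methoxy-4-oxo-4H-chromen-2-yl)phenoxy]-6,8-dihydro-4H-chromene-4,5,7-trione (transient, no defined configuration at C8'') | O=C1CC(=O)c2c(=O)cc(-c3ccc(OCc4ccccc4)cc3)oc2C1Oc1ccc(-c2cc(=O)c3c(OCc4ccccc4)cc(OC)cc3o2)cc1 | intermediate
20 | 2-[4-(benzyloxy)phenyl]-8-[4-(5-benzyloxy-7-methoxy-4-oxo-4H-chromen-2-yl)phenoxy]-5,7-dihydroxy-4H-chromen-4-one (key-step product) | COc1cc(OCc2ccccc2)c2c(=O)cc(-c3ccc(Oc4c(O)cc(O)c5c(=O)cc(-c6ccc(OCc7ccccc7)cc6)oc45)cc3)oc2c1 | intermediate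
21 | 5,7-dihydroxy-8-[4-(5-hydroxy-7-methoxy-4-oxo-4H-chromen-2-yl)phenoxy]-2-(4-hydroxyphenyl)-4H-chromen-4-one | COc1cc(O)c2c(=O)cc(-c3ccc(Oc4c(O)cc(O)c5c(=O)cc(-c6ccc(O)cc6)oc45)cc3)oc2c1 | target

Total step count: 9
Longest linear sequence: 8 (steps 1, 2, 3, 5, 6, 7, 8, 9)

Steps most likely to fail

1. Step 8.
* What may go wrong: deprotonation may stop at the C6'' enolate, whose charge lowers the electrophilicity of C7''. O-acylation through O4'', intermolecular condensation, or opening of a pyranone ring by liberated methoxide may then overtake ring closure.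
* Fallback (known chemistry, from 1 back to 21): the diaryl ether is made by an Ullmann-type coupling on a finished 8-iodoflavone.
* Purchased apigenin would be perbenzylated (BnBr, K2CO3, DMF, 80 °C) to 5,7,4'-tri-O-benzylapigenin F1.
* Electrophilic iodination of this fully alkylated flavone (I2, AgO2CCF3, CH2Cl2) should go to C8 and give 8-iodo-5,7,4'-tri-O-benzylapigenin F2.
* Copper-catalysed etherification of the 4'-OH of 1 with F2 (CuI, picolinic acid, K3PO4, DMSO, 90–100 °C) should give the 5'',7'',4'''-tri-O-benzyl ether of the target F3.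
* Hydrogenolysis under the conditions of step 9 then leads to 21.

2. Step 5.
* What may go wrong: O-acylation of the magnesium enolate, conjugate addition of chloride or pyridine to the alkynoyl chloride, or closure through the ester oxygen with loss of the tert-butyl group.
* Fallback (from 5 and 11 back to 14, bypassing 8 and 12): nucleophile and electrophile are exchanged, so the pyranone C2–C3 bond is formed instead of C3–C4.
* Acid 11 would be activated with CDI to 1-{3-[4-(benzyloxy)phenyl]prop-2-ynoyl}imidazole F4. This is homologated with 6 (MgCl2, Et3N) to tert-butyl 5-[4-(benzyloxy)phenyl]-3-oxopent-4-ynoate F5.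
* Acid 5 would be converted with oxalyl chloride into 2-[4-(5-benzyloxy-7-methoxy-4-oxo-4H-chromen-2-yl)phenoxy]acetyl chloride F6.
* C-acylation of the magnesium enolate of F5 with F6 (MgCl2, pyridine, CH2Cl2) gives the same tricarbonyl ester 13, which closes to 14.

3. Step 7.
* What may go wrong: slow acyl transfer from a carbonyl group flanked on both sides, and attack of imidazole on C2 or C6 of the pyranone during the long reaction time.
* Fallback (from 15 back to 18): the two carbons are supplied by Meldrum's acid instead of a malonate half-ester.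
* Acid 15 would be turned with oxalyl chloride and cat. DMF into 6-[4-(benzyloxy)phenyl]-2-{[4-(5-benzyloxy-7-methoxy-4-oxo-4H-chromen-2-yl)phenoxy]methyl}-4-oxo-4H-pyran-3-carbonyl chloride F7.
* F7 would acylate Meldrum's acid (pyridine, CH2Cl2, 0 °C) to the acyl Meldrum's acid F8.
* Alcoholysis of F8 in refluxing MeOH–toluene gives 18.

Further compounds
F1 | step 8 | 5,7,4'-tri-O-benzylapigenin | O=c1cc(-c2ccc(OCc3ccccc3)cc2)oc2cc(OCc3ccccc3)cc(OCc3ccccc3)c12
F2 | step 8 | 8-iodo-5,7,4'-tri-O-benzylapigenin | O=c1cc(-c2ccc(OCc3ccccc3)cc2)oc2c(I)c(OCc3ccccc3)cc(OCc3ccccc3)c12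
F3 | step 8 | 5'',7'',4'''-tri-O-benzyl ether of the target | COc1cc(O)c2c(=O)cc(-c3ccc(Oc4c(OCc5ccccc5)cc(OCc5ccccc5)c5c(=O)cc(-c6ccc(OCc7ccccc7)cc6)oc45)cc3)oc2c1
F4 | step 5 | 1-{3-[4-(benzyloxy)phenyl]prop-2-ynoyl}imidazole | O=C(C#Cc1ccc(OCc2ccccc2)cc1)n1ccnc1
F5 | step 5 | tert-butyl 5-[4-(benzyloxy)phenyl]-3-oxopent-4-ynoate | CC(C)(C)OC(=O)CC(=O)C#Cc1ccc(OCc2ccccc2)cc1
F6 | step 5 | 2-[4-(5-benzyloxy-7-methoxy-4-oxo-4H-chromen-2-yl)phenoxy]acetyl chloride | ClC(=O)COc1ccc(-c2cc(=O)c3c(OCc4ccccc4)cc(OC)cc3o2)cc1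
F7 | step 7 | 6-[4-(benzyloxy)phenyl]-2-{[4-(5-benzyloxy-7-methoxy-4-oxo-4H-chromen-2-yl)phenoxy]methyl}-4-oxo-4H-pyran-3-carbonyl chloride | ClC(=O)c1c(COc2ccc(-c3cc(=O)c4c(OCc5ccccc5)cc(OC)cc4o3)cc2)oc(-c2ccc(OCc3ccccc3)cc2)cc1=O
F8 | step 7 | 5-acyl-2,2-dimethyl-1,3-dioxane-4,6-dione derived from acid 15 (acyl Meldrum's acid) | CC1(C)OC(=O)C(C(=O)c2c(COc3ccc(-c4cc(=O)c5c(OCc6ccccc6)cc(OC)cc5o4)cc3)oc(-c3ccc(OCc4ccccc4)cc3)cc2=O)C(=O)O1
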